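## Structural features

The target is a hexahydro-1H-cyclopenta[c]isoxazole in which an isoxazolidine (N1, O2, C3, C3a, C6a) is cis-fused through the C3a–C6a bond to an otherwise unsubstituted cyclopentane (C3a, C4, C5, C6, C6a). N1 carries a 12-(pyridin-3-yl)dodecyl chain and C3 an 8-(pyridin-3-yl)octyl chain, so apart from the N–O unit the only functional groups are two remote, basic 3-alkylpyridines. Three contiguous stereocentres, C3 (S), C3a (S) and C6a (R), lie on the heterocycle, with H3, H3a and H6a mutually cis, which places the C3 chain on the concave face next to C4. The N–O bond is the fragile element (hydrogenolysis, dissolving or low-valent metals). The pyridines are nucleophilic, oxidisable at nitrogen and good ligands for boranes, Lewis acids and palladium, so every oxidation, Lewis-acid and metal-catalysed step has to allow for them. The real difficulty is the stereotriad around a trisubstituted hydroxylamine: absolute configuration at the unactivated C6a, the cis ring fusion and the endo alkyl group at C3, all without a reduction that would cut N–O. The strategy exploits the fact that the N-bearing C6a is bonded to C3a, which carries the exocyclic C3 at the carbonyl oxidation level once O2–C3 is opened. That 2-aminocyclopentyl ketone is what a 2-alkylcyclohex-2-en-1-amine leaves behind when its ring contracts and its C2 is pushed out as the ketone carbon, so C3a (alpha to the carbonyl) and C3 (the carbonyl) can both be set late from the single centre C6a.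

## Logic of the disconnections

**21 to 20.** The C3–H bond is cut (hydride), raising C3 to the hemiketal level. C3 then needs no earlier control, because a cis-fused bicyclic cation should accept hydride on its convex face, which is the face that gives the 3S centre. The forward step needs a Lewis acid in excess over the two pyridines and a reductant that leaves N–O alone.

**20 to 17 (through 19 and 18).** The O2–C3 bond is opened (ring–chain tautomerism), C3a is allowed to be trans, and the N-hydroxy group is masked as a benzoate. This removes the bicycle and one stereocentre. The forward step must cleave the ester, epimerise C3a by enolisation and let only the cis isomer close, without expelling nitrogen from the beta position.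

**17 to 16.** The N1–O2 bond is cut back to a secondary amine. A diacyl peroxide puts oxygen on nitrogen directly, so no peracid has to be used beside the pyridines. The demand is chemoselectivity for the aliphatic amine.

**16 to 15.** An N–S bond to a 2-nitrobenzenesulfonyl group is added retrosynthetically. The nitrogen must be non-basic and non-oxidisable in the oxidative step, and the same group enables the earlier C–N coupling. Its removal must be mild enough not to enolise the beta-sulfonamido ketone.

**15 to 13 (key).** The C3a–C6a bond is cut and C6a is rejoined to the ketone carbon, which returns a cyclohexene with the octyl chain on C2 and nitrogen on C1. The cyclopentane and its 1,2-relationship are traded for a six-membered ring with one stereocentre. The forward step requires Markovnikov delivery of methanol to C2, migration of C1 with retention, and masking of the pyridines.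

**13 to 9 and 12 (12 from 11).** The sp2–sp3 bond between C2 and the chain is cut. The vinyl iodide comes from the enone, and attaching the pyridine chain only after the stereocentre exists keeps a boron-binding pyridine out of the asymmetric reduction. The forward B-alkyl coupling must tolerate the nitroarene and a flanking tertiary sulfonamide.

**9 to 8 and 5.** The C1–N bond is cut. A Mitsunobu displacement turns a carbinol stereocentre into the amine stereocentre with inversion, so the alcohol must be S and the nucleophile must be acidic (hence the sulfonamide). Azide is excluded because an allylic azide would racemise by sigmatropic shift.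

**8 to 7 to 6.** The C1–H bond (asymmetric hydride) and the C2–I bond are cut. This is the only reagent-controlled stereochemical step of the route, and the iodine serves both as the large group for the reduction and as the coupling handle.

**5 to 3 to 1 and 2.** The N–C bond to the dodecyl chain (Mitsunobu reaction of a Boc-activated sulfonamide) and the picolyl C–C bond are cut. The forward alkylation uses excess picolyl anion so that the hydroxyl of 2 needs no protection.

**11 to 1 and 10.** The picolyl C–C bond is cut. This is a single alkylation, and the terminal alkene is the latent borane.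

## Other disconnections considered

Alternative 1: The cut is N1–C6a. The open-chain precursor is O-{(1S)-1-[(1S)-cyclopent-2-en-1-yl]-9-(pyridin-3-yl)nonyl}-N-[12-(pyridin-3-yl)dodecyl]hydroxylamine A1. A1 would be reached by allylboration of an aldehyde with a cyclopentenylboron reagent, then O-amination and N-alkylation. N-Iodosuccinimide would turn the ring alkene of A1 into an iodonium ion on the face away from the C3a substituent, and nitrogen would attack C6a anti to iodine (5-exo). This would give (3S,3aS,6S,6aS)-6-iodo-1-[12-(pyridin-3-yl)dodecyl]-3-[8-(pyridin-3-yl)octyl]hexahydro-1H-cyclopenta[c]isoxazole A2. Radical deiodination of A2 would give 21.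
- In its favour: C3 and C3a are made together through a closed six-membered transition state, the ring fusion can only be cis, no epimerisation is needed, and N–O is brought in intact.
- Against it here: the allylboration of an aliphatic aldehyde must be both enantio- and diastereoselective, and its intrinsic syn/anti sense has to match the target (or the C3–O bond must be made with inversion). The hydroxylamine N–H and both pyridines of A1 compete for the iodonium source. Iodine ends up at C6 of A2, which is bare in the target, and must then be removed without touching N–O.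
- Comparison: on structure it controls all three centres by transition-state geometry, whereas the chosen plan controls one by reagent and two by substrate. On mechanism the halocyclisation is the better-precedented ring-forming event, so it is the better of the two on that point. On handling the pyridines against an electrophilic iodine reagent the two are equal. Step economy is about equal, since iodine installation and removal and the two-stage hydroxylamine assembly offset the sulfonamide steps. The chosen plan is preferred because its absolute configuration rests on one very dependable ketone reduction.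

Alternative 2: The cut is C3a–C4. LiN(SiMe3)2 would deprotonate (3R)-3-(3-chloropropyl)-2-[12-(pyridin-3-yl)dodecyl]isoxazolidin-5-one A3 alpha to the carbonyl, and the enolate of A3 would displace chloride (5-exo-tet). This would give (3aS,6aR)-1-[12-(pyridin-3-yl)dodecyl]hexahydro-3H-cyclopenta[c]isoxazol-3-one A4. A single addition of the C3 chain as a carbon nucleophile to the lactone carbonyl of A4 would give 20, which is then reduced as in the chosen route.
- In its favour: C6a and the N–O bond would arrive together by asymmetric conjugate addition, the fusion in A4 is necessarily cis so C3a needs no equilibration, and the end game is shared.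
- Against it here: the enolate of A3 has a beta nitrogen and can open by elimination. A4 is an O-acyl hydroxylamine, an acylating and N-electrophilic species, so mono-addition of a basic organometallic competes with N–O cleavage, double addition and enolisation. The nucleophile would itself carry a pyridine.
- Comparison: on structure it is equal for C3 (same convex-face hydride) and better for C3a. On mechanism an enolate alkylation is simpler in type than a 1,2-shift, but it is run on a more fragile heterocycle. On step economy it is equal or slightly better. The chosen plan avoids strong base and organometallics on an N–O lactone.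

Alternative 3: The cuts are N1–O2 and O2–C3, made together. m-CPBA would oxidise (4aR,7aR)-1-[12-(pyridin-3-yl)dodecyl]-2,4a,5,6,7,7a-hexahydro-1H-cyclopenta[b]pyridine A5 at the ring nitrogen. The product would be (4aR,7aR)-1-[12-(pyridin-3-yl)dodecyl]-2,4a,5,6,7,7a-hexahydro-1H-cyclopenta[b]pyridine 1-oxide A6. In A6 a [2,3]-Meisenheimer shift would move oxygen to C4 while N–CH2 breaks, giving (3S,3aS,6aR)-3-ethenyl-1-[12-(pyridin-3-yl)dodecyl]hexahydro-1H-cyclopenta[c]isoxazole A7. The vinyl group of A7 would then be extended by cross-metathesis and saturated.
- In its favour: two ring bonds including N–O form in one operation with no nitrogen protecting group, the cis fusion is inherited from A5, and chirality is relayed suprafacially.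
- Against it here: the shift in A6 has to occur inside a six-membered ring, with the oxide oxygen spanning N1 and C4 in a strained bridged transition state. Homolytic 1,2-shift (ring expansion) and Cope elimination into the dodecyl chain are plausible competitors. The C3 configuration is dictated by that geometry and cannot be chosen. The peracid also threatens the pyridines. The chain of A7 must still be built by a cross-metathesis that basic pyridines hamper and by an alkene reduction that spares N–O.
- Comparison: on bond economy of the key step and on freedom from protecting groups it is the better plan. On mechanistic security it is the weaker. On overall step count it is about equal once the chain extension is counted.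

Key step: step 8

Remark on the chemistry: hemiketal 20 is assumed to form as a mixture of C3 anomers. This does not matter because both ionise to the same cation in step 12.

Remark on the chemistry: the sense of the CBS reduction is assigned by the usual large/small-group model, with the iodovinyl arm as the large group. The (1R) centre of 9 and 13 becomes C6a (R) of 21 with unchanged spatial arrangement.

## Route

Step 1
Reactants: 1 3-methylpyridine; 2 11-bromoundecan-1-ol
Product: 3 12-(pyridin-3-yl)dodecan-1-ol
Conditions: 1 (2.5 equiv), LiN(i-Pr)2 (2.4 equiv), THF/DMPU, −78 °C; then 2 (1 equiv), −78 °C → rt; aq. NH4Cl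
Reagents that add atoms: none
Why: Lateral lithiation of 3-methylpyridine gives 3-picolyllithium; one equivalent is consumed by the hydroxyl of 2 and the excess anion displaces the primary bromide (SN2 picolyl alkylation), so no hydroxyl protection is needed. Excess 3-methylpyridine is volatile and the product can be purified by acid–base extraction.

Step 2
Reactants: 3 12-(pyridin-3-yl)dodecan-1-ol
Product: 5 2-nitro-N-[12-(pyridin-3-yl)dodecyl]benzenesulfonamide, via N-Boc sulfonamide 4 (not isolated)
Conditions: NsNHBoc, PPh3, DIAD, THF, 0 °C → rt; concentrate; then TFA/CH2Cl2, rt; aq. NaHCO3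
Reagents that add atoms: tert-butyl [(2-nitrophenyl)sulfonyl]carbamate, CC(C)(C)OC(=O)NS(=O)(=O)c1ccccc1[N+](=O)[O-]
Why: Mitsunobu N-alkylation of the acidic N-Boc sulfonamide by the primary alcohol stops at monoalkylation, and TFA then removes the Boc group to leave the N–H sulfonamide needed for step 5. The basic pyridine allows Ph3PO and the hydrazine dicarboxylate to be washed out by acid–base extraction.

Step 3
Reactants: 6 cyclohex-2-en-1-one
Product: 7 2-iodocyclohex-2-en-1-one
Conditions: I2, K2CO3, 4-(dimethylamino)pyridine (cat.), THF/H2O, rt
Reagents that add atoms: iodine, II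
Why: Amine-catalysed alpha-iodination of an enone (conjugate addition of the amine, iodination of the enolate, elimination of the amine), a standard entry to 2-iodocycloalkenones.

Step 4
Reactants: 7 2-iodocyclohex-2-en-1-one
Product: 8 (1S)-2-iodocyclohex-2-en-1-ol
Conditions: (R)-1-methyl-3,3-diphenyltetrahydro-1H,3H-pyrrolo[1,2-c][1,3,2]oxazaborole [(R)-Me-CBS, 10 mol %], BH3·SMe2, THF, 0 °C; MeOH quench
Reagents that add atoms: none
Why: CBS reduction: the iodovinyl arm acts as the large group and the ring CH2 as the small one, so the (R)-oxazaborolidine should deliver hydride to the carbonyl face that gives the (S)-carbinol. No Lewis-basic pyridine is present yet to compete for boron, which is why the reduction precedes chain attachment.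

Step 5
Reactants: 8 (1S)-2-iodocyclohex-2-en-1-ol; 5 2-nitro-N-[12-(pyridin-3-yl)dodecyl]benzenesulfonamide
Product: 9 N-[(1R)-2-iodocyclohex-2-en-1-yl]-2-nitro-N-[12-(pyridin-3-yl)dodecyl]benzenesulfonamide
Conditions: PPh3, DIAD, toluene, 0 °C → rt
Reagents that add atoms: none
Why: Fukuyama–Mitsunobu reaction: the sulfonamide anion displaces the allylic oxyphosphonium group by SN2 with inversion, turning the (S)-alcohol into the (R)-sulfonamide whose carbon becomes C6a. The electron-withdrawing vinyl iodide disfavours ionisation and allylic transposition.

Step 6
Reactants: 1 3-methylpyridine; 10 7-bromohept-1-ene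
Product: 11 3-(oct-7-en-1-yl)pyridine
Conditions: LiN(i-Pr)2, THF/DMPU, −78 °C; then 10, −78 °C → rt
Reagents that add atoms: none
Why: The same picolyl anion alkylation as in step 1, on an unfunctionalised primary bromide; the terminal alkene is inert to the base.

Step 7
Reactants: 11 3-(oct-7-en-1-yl)pyridine; 9 N-[(1R)-2-iodocyclohex-2-en-1-yl]-2-nitro-N-[12-(pyridin-3-yl)dodecyl]benzenesulfonamide
Product: 13 N-{(1R)-2-[8-(pyridin-3-yl)octyl]cyclohex-2-en-1-yl}-2-nitro-N-[12-(pyridin-3-yl)dodecyl]benzenesulfonamide, via B-alkyl-9-BBN 12 (not isolated)
Conditions: 11 (1.5 equiv), 9-BBN (1.6 equiv), THF, rt → 60 °C; then degassed aq. Cs2CO3; then 9, PdCl2(dppf) (dppf = 1,1'-bis(diphenylphosphino)ferrocene, 5 mol %), AsPh3, DMF, 50 °C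
Reagents that add atoms: none
Why: B-alkyl Suzuki–Miyaura coupling: anti-Markovnikov hydroboration gives the primary alkylborane, which after base activation transmetalates to the vinylpalladium iodide formed by oxidative addition of zerovalent palladium to 9, and reductive elimination forms the sp2–sp3 bond with the stereocentre and nosyl group as spectators. Extra 9-BBN and warming compensate for reversible pyridine–borane complexation, and the aqueous base destroys residual B–H before the nitroarene is introduced.

Step 8
Reactants: 13 N-{(1R)-2-[8-(pyridin-3-yl)octyl]cyclohex-2-en-1-yl}-2-nitro-N-[12-(pyridin-3-yl)dodecyl]benzenesulfonamide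
Product: 15 N-{(1R,2R)-2-[9-(pyridin-3-yl)nonanoyl]cyclopentyl}-2-nitro-N-[12-(pyridin-3-yl)dodecyl]benzenesulfonamide, via dimethyl ketal 14 (not isolated)
Conditions: TsOH·H2O (2.2 equiv), MeOH/CH(OMe)3, 0 °C; PhI(OH)OTs (1.2 equiv), 0 °C → rt; then 1 M HCl, THF, rt; aq. NaHCO3
Reagents that add atoms: water, O
Why: With both pyridines held as pyridinium tosylates, the trivalent iodine electrophile PhI(OMe)OTs engages only the trisubstituted C2=C3 bond, on the face anti to the bulky allylic sulfonamide, and methanol opens the adduct at the tertiary C2 (Markovnikov, trans-diaxial). After ring inversion the equatorial C3–I bond is antiperiplanar to the ring bond C1–C2, which shifts to C3 with inversion there as iodobenzene leaves, while the C2 methoxy group stabilises the resulting oxocarbenium ion; methanol gives ketal 14 and aqueous acid the ketone 15. This is the established hypervalent-iodine oxidative ring contraction of 1-alkylcyclohexenes to acylcyclopentanes, a semipinacol-type 1,2-alkyl shift. The five-membered ring arises by contraction (bond C1–C2 exchanged for C1–C3) and not by a cyclisation, so no ring-closure mode in the usual sense applies. The migrating C1 keeps its configuration, which carries the (R) centre from steps 4 and 5 into C6a. The new centre C3a should form trans to nitrogen (anti addition, then inversion at C3), but nothing depends on it because it is alpha to the ketone and is reset in step 11. The selectivity that matters is regiochemical: methanol must add to C2 so that C1 and not C4 migrates, and the C2 alkyl chain secures this by making C2 the only tertiary terminus. The fully substituted, electron-poor nosyl nitrogen can neither be oxidised nor participate.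

Step 9
Reactants: 15 N-{(1R,2R)-2-[9-(pyridin-3-yl)nonanoyl]cyclopentyl}-2-nitro-N-[12-(pyridin-3-yl)dodecyl]benzenesulfonamide
Product: 16 1-[(1R,2R)-2-{[12-(pyridin-3-yl)dodecyl]amino}cyclopentyl]-9-(pyridin-3-yl)nonan-1-one
Conditions: PhSH, K2CO3, MeCN, 0 °C → rt
Reagents that add atoms: none
Why: Fukuyama deprotection: thiolate adds ipso to the nitroarene (Meisenheimer complex) and the sulfonamide collapses with loss of SO2 to the secondary amine. The weakly basic thiolate/carbonate system at or below room temperature is chosen so that the ketone is not enolised, since an enolate could expel the sulfonamide by E1cB.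

Step 10
Reactants: 16 1-[(1R,2R)-2-{[12-(pyridin-3-yl)dodecyl]amino}cyclopentyl]-9-(pyridin-3-yl)nonan-1-one
Product: 17 O-benzoyl-N-{(1R,2R)-2-[9-(pyridin-3-yl)nonanoyl]cyclopentyl}-N-[12-(pyridin-3-yl)dodecyl]hydroxylamine
Conditions: (PhCO2)2 (water-wet, 1.2 equiv), K2HPO4, DMF, rt
Reagents that add atoms: dibenzoyl peroxide, O=C(OOC(=O)c1ccccc1)c1ccccc1
Why: The secondary amine attacks the peroxide O–O bond to give the O-benzoyl hydroxylamine directly, with the phosphate buffer trapping benzoic acid and suppressing N-benzoylation. The N–O bond is thus made without a peracid, so the far less nucleophilic pyridines and the ketone are left alone.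

Step 11
Reactants: 17 O-benzoyl-N-{(1R,2R)-2-[9-(pyridin-3-yl)nonanoyl]cyclopentyl}-N-[12-(pyridin-3-yl)dodecyl]hydroxylamine
Product: 20 (3aS,6aR)-1-[12-(pyridin-3-yl)dodecyl]-3-[8-(pyridin-3-yl)octyl]hexahydro-1H-cyclopenta[c]isoxazol-3-ol, via trans N-hydroxy ketone 18 (not isolated), via cis N-hydroxy ketone 19 (not isolated)
Conditions: K2CO3, degassed MeOH, rt, argon
Reagents that add atoms: none
Why: Methanolysis of the activated O-acyl hydroxylamine frees the N-hydroxy group, and carbonate/methoxide reversibly enolises the ketone so that C3a equilibrates. Only the cis epimer 19 can close (5-exo-trig addition of N–OH to the carbonyl), because a trans-fused bicyclo[3.3.0] hemiketal is prohibitively strained, so the equilibrium should drain to 20 and C3a (S) is set under thermodynamic control relative to the fixed C6a.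

Step 12
Reactants: 20 (3aS,6aR)-1-[12-(pyridin-3-yl)dodecyl]-3-[8-(pyridin-3-yl)octyl]hexahydro-1H-cyclopenta[c]isoxazol-3-ol
Product: 21 (3S,3aS,6aR)-1-[12-(pyridin-3-yl)dodecyl]-3-[8-(pyridin-3-yl)octyl]hexahydro-1H-cyclopenta[c]isoxazole
Conditions: Et3SiH (6 equiv), BF3·OEt2 (5 equiv), CH2Cl2, −78 → −20 °C; aq. NaHCO3
Reagents that add atoms: none
Why: Ionic hydrogenation of a cyclic hemiketal: BF3 (in excess because both pyridines bind it) ionises C3–OH to the bicyclic N-alkoxy oxocarbenium ion, and Et3SiH should deliver hydride to its convex face, the face bearing H3a and H6a. H3 then ends cis to both ring-fusion hydrogens with the octyl chain on the concave face, which is 3S; the silane does not reduce the N–O bond.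

## Compound list

1 | 3-methylpyridine | Cc1cccnc1 | starting material
2 | 11-bromoundecan-1-ol | OCCCCCCCCCCCBr | starting material
3 | 12-(pyridin-3-yl)dodecan-1-ol | OCCCCCCCCCCCCc1cccnc1 | intermediate
4 | tert-butyl N-[(2-nitrophenyl)sulfonyl]-N-[12-(pyridin-3-yl)dodecyl]carbamate | CC(C)(C)OC(=O)N(CCCCCCCCCCCCc1cccnc1)S(=O)(=O)c1ccccc1[N+](=O)[O-] | intermediate (not isolated)
5 | 2-nitro-N-[12-(pyridin-3-yl)dodecyl]benzenesulfonamide | O=S(=O)(NCCCCCCCCCCCCc1cccnc1)c1ccccc1[N+](=O)[O-] | intermediate
6 | cyclohex-2-en-1-one | O=C1C=CCCC1 | starting material
7 | 2-iodocyclohex-2-en-1-one | O=C1CCCC=C1I | intermediate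
8 | (1S)-2-iodocyclohex-2-en-1-ol | O[C@H]1CCCC=C1I | intermediate
9 | N-[(1R)-2-iodocyclohex-2-en-1-yl]-2-nitro-N-[12-(pyridin-3-yl)dodecyl]benzenesulfonamide | c1cncc(CCCCCCCCCCCCN(S(=O)(=O)c2ccccc2[N+](=O)[O-])[C@@H]2CCCC=C2I)c1 | intermediate
10 | 7-bromohept-1-ene | C=CCCCCCBr | starting material
11 | 3-(oct-7-en-1-yl)pyridine | C=CCCCCCCc1cccnc1 | intermediate
12 | 9-[8-(pyridin-3-yl)octyl]-9-borabicyclo[3.3.1]nonane | c1cncc(CCCCCCCCB2C3CCCC2CCC3)c1 | intermediate (not isolated)
13 | N-{(1R)-2-[8-(pyridin-3-yl)octyl]cyclohex-2-en-1-yl}-2-nitro-N-[12-(pyridin-3-yl)dodecyl]benzenesulfonamide | c1cncc(CCCCCCCCCCCCN(S(=O)(=O)c2ccccc2[N+](=O)[O-])[C@@H]2CCCC=C2CCCCCCCCc2cccnc2)c1 | intermediate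
14 | N-{(1R,2R)-2-[1,1-dimethoxy-9-(pyridin-3-yl)nonyl]cyclopentyl}-2-nitro-N-[12-(pyridin-3-yl)dodecyl]benzenesulfonamide | c1cncc(CCCCCCCCCCCCN(S(=O)(=O)c2ccccc2[N+](=O)[O-])[C@@H]2CCC[C@H]2C(OC)(OC)CCCCCCCCc2cccnc2)c1 | intermediate (not isolated)
15 | N-{(1R,2R)-2-[9-(pyridin-3-yl)nonanoyl]cyclopentyl}-2-nitro-N-[12-(pyridin-3-yl)dodecyl]benzenesulfonamide (trans) | c1cncc(CCCCCCCCCCCCN(S(=O)(=O)c2ccccc2[N+](=O)[O-])[C@@H]2CCC[C@H]2C(=O)CCCCCCCCc2cccnc2)c1 | intermediate
16 | 1-[(1R,2R)-2-{[12-(pyridin-3-yl)dodecyl]amino}cyclopentyl]-9-(pyridin-3-yl)nonan-1-one | c1cncc(CCCCCCCCCCCCN[C@@H]2CCC[C@H]2C(=O)CCCCCCCCc2cccnc2)c1 | intermediate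
17 | O-benzoyl-N-{(1R,2R)-2-[9-(pyridin-3-yl)nonanoyl]cyclopentyl}-N-[12-(pyridin-3-yl)dodecyl]hydroxylamine | c1cncc(CCCCCCCCCCCCN(OC(=O)c2ccccc2)[C@@H]2CCC[C@H]2C(=O)CCCCCCCCc2cccnc2)c1 | intermediate
18 | N-{(1R,2R)-2-[9-(pyridin-3-yl)nonanoyl]cyclopentyl}-N-[12-(pyridin-3-yl)dodecyl]hydroxylamine (trans) | c1cncc(CCCCCCCCCCCCN(O)[C@@H]2CCC[C@H]2C(=O)CCCCCCCCc2cccnc2)c1 | intermediate (not isolated)
19 | N-{(1R,2S)-2-[9-(pyridin-3-yl)nonanoyl]cyclopentyl}-N-[12-(pyridin-3-yl)dodecyl]hydroxylamine (cis) | c1cncc(CCCCCCCCCCCCN(O)[C@@H]2CCC[C@@H]2C(=O)CCCCCCCCc2cccnc2)c1 | intermediate (not isolated)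
20 | (3aS,6aR)-1-[12-(pyridin-3-yl)dodecyl]-3-[8-(pyridin-3-yl)octyl]hexahydro-1H-cyclopenta[c]isoxazol-3-ol (cis-fused; C3 as either anomer) | c1cncc(CCCCCCCCCCCCN2OC(O)(CCCCCCCCc3cccnc3)[C@H]3CCC[C@H]32)c1 | intermediate
21 | (3S,3aS,6aR)-1-[12-(pyridin-3-yl)dodecyl]-3-[8-(pyridin-3-yl)octyl]hexahydro-1H-cyclopenta[c]isoxazole | c1cncc(CCCCCCCCCCCCN2O[C@@H](CCCCCCCCc3cccnc3)[C@H]3CCC[C@H]32)c1 | target

## Step count and least certain steps

Total: 12 steps. Longest linear sequence: 9 steps (steps 3, 4, 5, 7, 8, 9, 10, 11 and 12, from 6 through 7, 8, 9, 13, 15, 16, 17 and 20 to 21). The branch from 1 and 2 through 3 and 5 into 9 is equally long.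

**Step 8 (key step).** Ring contraction of 1-alkylcyclohexenes by this reagent class is established, but a sulfonamide on the migrating carbon is an untried variation. The most likely failure is a retarded 1,2-shift, because the sulfonamide withdraws electron density from the migrating C1. Methanol could then displace the iodane at C3 (a 2,3-dimethoxy adduct), the chain could migrate in place of the ring bond, or proton loss could give an allylic ether. Incomplete protonation of the pyridines would also let them ligate the iodine reagent. Fallback, from 13 back to 15 by a stepwise halohydrin semipinacol route: NBS in aqueous THF containing TsOH (bromonium anti to nitrogen, water at the tertiary C2) should give N-[(1R,2R,3R)-3-bromo-2-hydroxy-2-[8-(pyridin-3-yl)octyl]cyclohexyl]-2-nitro-N-[12-(pyridin-3-yl)dodecyl]benzenesulfonamide F1. AgBF4 in CH2Cl2 (monovalent silver as halide abstractor, in excess because both pyridines bind it) would then trigger the same C1 shift from the free hydroxyl, a stronger donor than methoxy, and deliver 15 directly. The leaving group can thus be activated separately and at low temperature.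

**Step 5.** The likely failure is slow SN2 at a secondary allylic centre flanked by iodine, with a bulky and only moderately acidic secondary sulfonamide as nucleophile. Elimination to the diene or alkylation of the hydrazide could then take over. Ionisation or SN2' attack would erode the enantiomeric purity, because the 2-iodocyclohexenyl system is constitutionally symmetric. Fallback, from 8 back to 9 by reversing the order of the two C–N bonds: Mitsunobu reaction of 8 with the smaller and more acidic NsNHBoc should give tert-butyl N-[(1R)-2-iodocyclohex-2-en-1-yl]-N-[(2-nitrophenyl)sulfonyl]carbamate F2. TFA would give N-[(1R)-2-iodocyclohex-2-en-1-yl]-2-nitrobenzenesulfonamide F3, and a second Mitsunobu alkylation of F3 with the primary alcohol 3 would give 9.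

**Step 7.** The likely failure is sluggish oxidative addition or transmetalation at a vinyl iodide crowded by the adjacent tertiary sulfonamide, made worse by pyridine binding to boron and palladium. Protodeiodination or beta-hydride elimination of the alkylpalladium species would then dominate. Fallback, from 7 back to 13 by coupling at the enone stage, where oxidative addition is fastest: 7 and 12 under the same palladium conditions should give 2-[8-(pyridin-3-yl)octyl]cyclohex-2-en-1-one F4. CBS reduction with near-stoichiometric (R)-Me-CBS and catecholborane (the pyridine competes for boron) would give (1S)-2-[8-(pyridin-3-yl)octyl]cyclohex-2-en-1-ol F5. Fukuyama–Mitsunobu coupling of F5 with 5 would give 13.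

**Step 9.** The likely failure is base-induced enolisation of the beta-sulfonamido ketone followed by E1cB loss of the sulfonamide, which would destroy C6a. Fallback, from 13 back to 16 with the ketone masked: step 8 is worked up with NaHCO3 without the acid hydrolysis so that ketal 14 is isolated. PhSH/K2CO3 on 14 should give (1R,2R)-2-[1,1-dimethoxy-9-(pyridin-3-yl)nonyl]-N-[12-(pyridin-3-yl)dodecyl]cyclopentan-1-amine F6, which cannot enolise, and dilute aqueous HCl in THF would then release 16.

**Step 11.** The likely failure is retro-aza-Michael expulsion of the hydroxylamine from the enolate and re-addition, which would erode the configuration at C6a. Incomplete epimerisation and aerial oxidation of the N-hydroxy group to a nitrone are further risks. Fallback, from 17 to 21 with ester cleavage separated from epimerisation, the latter run under acid through an enol: brief K2CO3/MeOH at 0 °C would stop at 18, which is isolated. Camphor-10-sulfonic acid (in excess over the pyridines) in MeOH/CH(OMe)3 at 40 °C should equilibrate C3a and trap the cis isomer as (3aS,6aR)-3-methoxy-1-[12-(pyridin-3-yl)dodecyl]-3-[8-(pyridin-3-yl)octyl]hexahydro-1H-cyclopenta[c]isoxazole F7. Et3SiH/BF3·OEt2 on F7 would give 21 through the same cation as in step 12.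

## Further compounds

F1 | step 8 | N-[(1R,2R,3R)-3-bromo-2-hydroxy-2-[8-(pyridin-3-yl)octyl]cyclohexyl]-2-nitro-N-[12-(pyridin-3-yl)dodecyl]benzenesulfonamide | c1cncc(CCCCCCCCCCCCN(S(=O)(=O)c2ccccc2[N+](=O)[O-])[C@@H]2CCC[C@@H](Br)[C@@]2(O)CCCCCCCCc2cccnc2)c1
F2 | step 5 | tert-butyl N-[(1R)-2-iodocyclohex-2-en-1-yl]-N-[(2-nitrophenyl)sulfonyl]carbamate | CC(C)(C)OC(=O)N([C@@H]1CCCC=C1I)S(=O)(=O)c1ccccc1[N+](=O)[O-]
F3 | step 5 | N-[(1R)-2-iodocyclohex-2-en-1-yl]-2-nitrobenzenesulfonamide | O=S(=O)(N[C@@H]1CCCC=C1I)c1ccccc1[N+](=O)[O-]
F4 | step 7 | 2-[8-(pyridin-3-yl)octyl]cyclohex-2-en-1-one | O=C1CCCC=C1CCCCCCCCc1cccnc1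
F5 | step 7 | (1S)-2-[8-(pyridin-3-yl)octyl]cyclohex-2-en-1-ol | O[C@H]1CCCC=C1CCCCCCCCc1cccnc1
F6 | step 9 | (1R,2R)-2-[1,1-dimethoxy-9-(pyridin-3-yl)nonyl]-N-[12-(pyridin-3-yl)dodecyl]cyclopentan-1-amine | c1cncc(CCCCCCCCCCCCN[C@@H]2CCC[C@H]2C(OC)(OC)CCCCCCCCc2cccnc2)c1
F7 | step 11 | (3aS,6aR)-3-methoxy-1-[12-(pyridin-3-yl)dodecyl]-3-[8-(pyridin-3-yl)octyl]hexahydro-1H-cyclopenta[c]isoxazole (C3 as either anomer) | c1cncc(CCCCCCCCCCCCN2OC(OC)(CCCCCCCCc3cccnc3)[C@H]3CCC[C@H]32)c1
A1 | alternative 1 | O-{(1S)-1-[(1S)-cyclopent-2-en-1-yl]-9-(pyridin-3-yl)nonyl}-N-[12-(pyridin-3-yl)dodecyl]hydroxylamine | c1cncc(CCCCCCCCCCCCNO[C@@H](CCCCCCCCc2cccnc2)[C@H]2CCC=C2)c1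
A2 | alternative 1 | (3S,3aS,6S,6aS)-6-iodo-1-[12-(pyridin-3-yl)dodecyl]-3-[8-(pyridin-3-yl)octyl]hexahydro-1H-cyclopenta[c]isoxazole | c1cncc(CCCCCCCCCCCCN2O[C@@H](CCCCCCCCc3cccnc3)[C@H]3CC[C@H](I)[C@H]32)c1
A3 | alternative 2 | (3R)-3-(3-chloropropyl)-2-[12-(pyridin-3-yl)dodecyl]isoxazolidin-5-one | c1cncc(CCCCCCCCCCCCN2OC(=O)C[C@H]2CCCCl)c1
A4 | alternative 2 | (3aS,6aR)-1-[12-(pyridin-3-yl)dodecyl]hexahydro-3H-cyclopenta[c]isoxazol-3-one | c1cncc(CCCCCCCCCCCCN2OC(=O)[C@H]3CCC[C@H]32)c1
A5 | alternative 3 | (4aR,7aR)-1-[12-(pyridin-3-yl)dodecyl]-2,4a,5,6,7,7a-hexahydro-1H-cyclopenta[b]pyridine | c1cncc(CCCCCCCCCCCCN2CC=C[C@H]3CCC[C@H]32)c1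
A6 | alternative 3 | (4aR,7aR)-1-[12-(pyridin-3-yl)dodecyl]-2,4a,5,6,7,7a-hexahydro-1H-cyclopenta[b]pyridine 1-oxide (configuration at nitrogen not specified) | c1cncc(CCCCCCCCCCCC[N+]2([O-])CC=C[C@H]3CCC[C@H]32)c1
A7 | alternative 3 | (3S,3aS,6aR)-3-ethenyl-1-[12-(pyridin-3-yl)dodecyl]hexahydro-1H-cyclopenta[c]isoxazole | c1cncc(CCCCCCCCCCCCN2O[C@@H](C=C)[C@H]3CCC[C@H]32)c1
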